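**Plan**
Retrosynthesis: remove the two acetates and the protecting groups; cut C9–C11 to a ring B enone (C9 carbonyl) and a C11–C15 organometallic from (S)-citronellol; return the C2/C3 diol to a C2=C3 alkene; open ring A at C3–C4; cut C10–C1 and C10–CH3 to reach (S)-carvone, which is ring B.
Enabling feature: C4 is a gem-dimethyl quaternary carbon attached to the C5 ring-fusion methine, so it equals an isopropenyl group plus one hydrogen atom; the isopropenyl carbon of carvone becomes C4 as a tertiary radical that closes ring A onto a C10 acryloyl unit.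
Forward order: ring B (carvone), then C10 quaternised (methyl, then acrolein aldol and oxidation), then ring A by the C3–C4 radical closure, then ring A oxygenation (C2=C3 alkene placed through the C1 oxygen, cis-dihydroxylation, C1 deoxygenation), then the side chain at C9 and adjustment of ring B, then deprotection and diacetylation.
Stereochemistry: C5 from (S)-carvone; C10 by aldol addition anti to the isopropenyl group; C2 and C3 by osmylation anti to the axial C10 methyl; C9 by axial protonation in the Li/NH3 reduction; C13 from (S)-citronellol.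

Key step: step 4

Remarks on the chemistry: labdane numbering is used for all bicyclic compounds (ring A = C1–C5 and C10, ring B = C5–C10, chain C11–C15), and faces are given relative to the C10 methyl; drawn in the usual orientation the target belongs to the ent-labdane series, which is why (S)-carvone is the required antipode. Centres that are removed later (C1 carbinol, C2 selenide, C9 carbinol) are drawn as the expected major epimer, and the two centres formed as mixtures (C6 of 3, carbinol of 6) are left open. Radicals and catalyst-bound species are treated as mechanism and carry no number.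

Step 1
Reactants: 1 (S)-carvone
Product: 3 (5S)-6-methylcarvone (C6 epimer mixture), via lithium dienolate of carvone 2 (not isolated)
Conditions: LiN(i-Pr)2, THF, −78 °C; MeI, −78 → 0 °C
Reagents that add atoms: iodomethane, CI
Why: Kinetic deprotonation at the α′ CH2 gives the cross-conjugated lithium dienolate, whose C-methylation (enolate alkylation) installs the future C10 methyl; the new centre is an epimer mixture that the next enolisation erases.

Step 2
Reactants: 3 (5S)-6-methylcarvone; 4 acrolein
Product: 6 aldol adduct 6-(1-hydroxyprop-2-en-1-yl)-6-methylcarvone (hydroxyallyl group trans to isopropenyl; carbinol epimers), via tetrasubstituted lithium enolate 5 (not isolated)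
Conditions: LiN(i-Pr)2, THF, −78 °C; acrolein, −78 °C; AcOH quench at −78 °C
Reagents that add atoms: none
Why: The tetrasubstituted lithium enolate should undergo a kinetic aldol addition (1,2-addition, cold quench against retro-aldol cleavage) on the face opposite the adjacent isopropenyl group, which fixes the quaternary C10 with the new chain trans to isopropenyl; the carbinol epimers converge in step 3.

Step 3
Reactants: 6 aldol adduct
Product: 7 6-acryloyl-6-methylcarvone (acryloyl trans to isopropenyl)
Conditions: Dess–Martin periodinane, CH2Cl2, 0 °C → rt; used without delay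
Reagents that add atoms: none
Why: Dess–Martin oxidation of the secondary allylic alcohol gives the vinyl ketone under neutral conditions, and since C10 is quaternary no stereocentre can epimerise.

Step 4
Reactants: 7 6-acryloyl-6-methylcarvone
Product: 8 trans-fused 4,4,8,10-tetramethyldecal-7-ene-1,9-dione
Conditions: Fe(acac)3 (30 mol %), PhSiH3 (2.5 equiv), EtOH/ethylene glycol (5:1), 0.02 M, degassed, 60 °C
Reagents that add atoms: none
Why: Fe(acac)3 and PhSiH3 in ethanol generate an iron hydride that transfers a hydrogen atom to the terminal CH2 of the isopropenyl group, so that this carbon becomes the second C4 methyl and C4 becomes a tertiary, nucleophilic radical. The radical adds to the unsubstituted β-carbon (C3) of the C10 acryloyl group, and the α-keto radical at C2 is reduced by divalent iron to the enolate and protonated by the solvent, which returns trivalent iron; the closest known reaction is the iron-mediated hydrogen-atom-transfer reductive olefin coupling (a Giese addition started by Mukaiyama-type hydrogen-atom transfer), here in its intramolecular form. Ring A closes in the 6-endo-trig mode through the new C3–C4 bond. No stereocentre is created: C5 and C10 are carried over from 7, and because the acryloyl and isopropenyl groups are trans the ring fusion can only be trans. The step needs hydrogen-atom transfer to the electron-rich 1,1-disubstituted alkene in preference to the two electron-poor enone alkenes, which the polarity of the metal hydride provides, and 6-endo in preference to 5-exo attack, which follows from polarity matching and from the stabilised α-keto radical (5-exo attack at C2 would leave an unstabilised primary radical); high dilution suppresses intermolecular addition.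

Step 5
Reactants: 8 decalenedione
Product: 10 2-(phenylselanyl)-1,9-dione (selenium anti to the C10 methyl), via C1 lithium enolate 9 (not isolated)
Conditions: LiN(i-Pr)2 (1.05 equiv), THF, −78 °C; PhSeCl, −78 °C
Reagents that add atoms: benzeneselenenyl chloride, Cl[Se]c1ccccc1
Why: Only the C1 ketone has α-hydrogens (at C2), so a single enolate forms and is selenenylated (enolate α-selenenylation), expected on the face anti to the C10 methyl; the C2 configuration is irrelevant because a syn hydrogen at C3 is available in either epimer.

Step 6
Reactants: 10 2-(phenylselanyl)-1,9-dione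
Product: 11 1-hydroxy-2-(phenylselanyl)-enone (C1 hydroxyl equatorial and syn to the C10 methyl)
Conditions: NaBH4, MeOH/CH2Cl2 (1:1), −78 → −40 °C; AcOH quench
Reagents that add atoms: none
Why: Borohydride should reduce the saturated, α-heteroatom-activated C1 ketone faster than the hindered conjugated C9 enone (chemoselective carbonyl reduction, as for the saturated ketone of the Wieland–Miescher ketone), with axial hydride delivery anti to the C10 methyl giving the equatorial C1 alcohol; the two carbonyls are differentiated here because after dehydrogenation both would be enones.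

Step 7
Reactants: 11 hydroxy selenide
Product: 13 allylic alcohol 1-hydroxy-4,4,8,10-tetramethyldecala-2,7-dien-9-one, via selenoxide 12 (not isolated)
Conditions: 30% H2O2 (aq), pyridine, CH2Cl2, 0 °C → rt
Reagents that add atoms: none
Why: Oxidation to the selenoxide and syn-elimination (selenoxide elimination) runs away from the carbinol carbon and places the alkene at C2=C3; the ring B enone is inert to H2O2 without base.

Step 8
Reactants: 13 allylic alcohol
Product: 14 1,2,3-triol (C2 and C3 hydroxyls anti to the C10 methyl; C1 hydroxyl syn)
Conditions: OsO4 (2 mol %), N-methylmorpholine N-oxide, acetone/H2O (4:1), rt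
Reagents that add atoms: N-methylmorpholine N-oxide, C[N+]1([O-])CCOCC1; water, O (both oxygens are passed on by the catalyst OsO4, O=[Os](=O)(=O)=O)
Why: Upjohn dihydroxylation should pick the isolated, electron-rich C2=C3 alkene over the conjugated α-methyl enone of ring B (as carvone is osmylated only at its non-conjugated alkene) and add to the face anti to the axial C10 and C4 methyls and anti to the allylic C1 hydroxyl, which sets C2 and C3.

Step 9
Reactants: 14 triol
Product: 15 2,3-O-isopropylidene derivative with free C1 hydroxyl
Conditions: Me2C(OMe)2, PPTS (cat.), CH2Cl2, rt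
Reagents that add atoms: 2,2-dimethoxypropane, COC(C)(C)OC
Why: Acetonide formation under thermodynamic control selects the cis C2/C3 diol (cis-fused dioxolane) over the trans-diequatorial C1/C2 pair.

Step 10
Reactants: 15 acetonide alcohol
Product: 16 C1 O-phenyl thionocarbonate
Conditions: PhOC(S)Cl, DMAP, MeCN, rt
Reagents that add atoms: O-phenyl chlorothionoformate, S=C(Cl)Oc1ccccc1
Why: DMAP-mediated thioacylation of the one free secondary alcohol gives the Barton–McCombie precursor under conditions too mild for retro-aldol cleavage of the β-hydroxy ketone.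

Step 11
Reactants: 16 thionocarbonate
Product: 17 2,3-O-isopropylidenedioxy-4,4,8,10-tetramethyldecal-7-en-9-one (C1 = CH2)
Conditions: Bu3SnH (5 equiv, 1 M), Et3B (cat.), air, PhMe, rt
Reagents that add atoms: none
Why: Barton–McCombie deoxygenation replaces the C1 oxygen by hydrogen; the high Bu3SnH concentration at room temperature is chosen so that hydrogen transfer outruns 3-exo attack of the C1 radical on the C9 carbonyl, and a carbon radical does not expel the β-oxygen at C2.

Step 12
Reactants: 18 (S)-citronellol
Product: 19 (S)-citronellol tert-butyldimethylsilyl ether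
Conditions: TBSCl, imidazole, CH2Cl2, rt
Reagents that add atoms: tert-butyldimethylsilyl chloride, CC(C)(C)[Si](C)(C)Cl
Why: Standard silylation of the primary alcohol; the TBS ether tolerates RuO4, t-BuLi, pyridinium chlorochromate and Li/NH3 and falls together with the acetonide in step 19.

Step 13
Reactants: 19 silyl ether
Product: 20 (S)-6-(tert-butyldimethylsilyloxy)-4-methylhexanoic acid
Conditions: RuCl3·xH2O (2 mol %), NaIO4 (4 equiv), EtOAc/MeCN/H2O, rt
Reagents that add atoms: sodium periodate, [Na+].[O-]I(=O)(=O)=O (oxygen passed on by catalytic RuO4)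
Why: Catalytic RuO4 cleaves the trisubstituted alkene to the carboxylic acid and acetone (oxidative alkene cleavage) without touching the remote stereocentre.

Step 14
Reactants: 20 carboxylic acid
Product: 22 (R)-tert-butyl[(5-iodo-3-methylpentyl)oxy]dimethylsilane, via acyl hypoiodite 21 (not isolated)
Conditions: PhI(OAc)2, I2, cyclohexane, hν (tungsten lamp), reflux
Reagents that add atoms: iodine, II
Why: Hunsdiecker-type iododecarboxylation through the acyl hypoiodite excises the surplus carbon, so that the iodide carbon becomes C11 and the stereocentre becomes C13 with two two-carbon arms.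

Step 15
Reactants: 17 acetonide enone; 22 iodide
Product: 25 C9 tertiary allylic alcohol carrying the side chain (chain anti to the C10 methyl), via alkyllithium 23 (not isolated), via alkylcerium dichloride 24 (not isolated)
Conditions: 22 (1.5 equiv), t-BuLi (3.0 equiv), Et2O, −78 °C; CeCl3 (anhydrous), THF, −78 °C; then 17, −78 → −40 °C; aq. NH4Cl
Reagents that add atoms: none
Why: Iodine–lithium exchange and transmetalation give a weakly basic organocerium that should add 1,2 to the hindered, non-enolisable C9 enone (organocerium addition), expected anti to the C10 methyl; the new carbinol centre disappears in step 16.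

Step 16
Reactants: 25 tertiary allylic alcohol
Product: 26 7-oxo-labd-8-ene 2,3-acetonide 15-TBS ether
Conditions: pyridinium chlorochromate ([C5H5NH][CrO3Cl]), 4 Å molecular sieves, CH2Cl2, rt
Reagents that add atoms: pyridinium chlorochromate, [O-][Cr](=O)(=O)Cl.c1cc[nH+]cc1 (supplies the C7 oxygen)
Why: Babler–Dauben oxidative transposition: the tertiary allylic chromate ester undergoes a [3,3] shift to C7 and is oxidised there, which moves the oxygen to C7 and the alkene to C8=C9.

Step 17
Reactants: 26 transposed enone
Product: 28 C7 enol triflate (alkene C7=C8; H-9 anti to the C10 methyl), via C7 lithium enolate 27 (not isolated)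
Conditions: Li (2.2 equiv), NH3 (l)/THF, t-BuOH (1 equiv), −78 °C; isoprene; NH3 evaporated; PhNTf2, THF, −78 → 0 °C
Reagents that add atoms: N-phenylbis(trifluoromethanesulfonimide), O=S(=O)(N(c1ccccc1)S(=O)(=O)C(F)(F)F)C(F)(F)F
Why: Dissolving-metal (Birch-type) reduction of the enone should protonate C9 axially, anti to the C10 methyl, so that the chain becomes equatorial and C9 is set; the regiodefined enolate is trapped on oxygen by PhNTf2, which locks the alkene at C7=C8.

Step 18
Reactants: 28 enol triflate
Product: 29 labd-7-ene-2,3,15-triol 2,3-acetonide 15-TBS ether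
Conditions: Pd(OAc)2 (5 mol %), PPh3 (10 mol %), Bu3N, HCO2H, DMF, 60 °C
Reagents that add atoms: none
Why: Palladium-catalysed formate reduction of the enol triflate (oxidative addition to zerovalent palladium, formate decarboxylation, reductive elimination) replaces the triflate by hydrogen without moving the alkene or touching C9.

Step 19
Reactants: 29 protected triol
Product: 30 labd-7-ene-2,3,15-triol
Conditions: 2 M HCl (aq)/THF (1:3), rt
Reagents that add atoms: none
Why: Dilute aqueous acid hydrolyses both the acetonide and the primary silyl ether (acetal and silyl ether hydrolysis), and the trisubstituted alkene should not migrate under these mild conditions.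

Step 20
Reactants: 30 triol
Product: 31 target CNP0144124.1
Conditions: Ac2O (2.2 equiv), pyridine, CH2Cl2, 0 °C → rt, no DMAP
Reagents that add atoms: acetic anhydride, CC(=O)OC(C)=O
Why: Selective acylation: the primary C15 and the equatorial C2 hydroxyls should be acetylated, while the axial C3 hydroxyl, shielded by the C4 gem-dimethyl group, is left free.

**Compound list**
1 | (S)-(+)-carvone | O=C1C(C)=CC[C@H](C(C)=C)C1 | starting material
2 | lithium dienolate of carvone (cross-conjugated; O–Li on C1, C1=C6, carvone numbering) | [Li]OC1=C[C@@H](C(C)=C)CC=C1C | intermediate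
3 | (5S)-6-methylcarvone, C6 epimer mixture (C6 left open) | O=C1C(C)=CC[C@H](C(C)=C)C1C | intermediate
4 | acrolein | C=CC=O | starting material
5 | tetrasubstituted lithium enolate of 6-methylcarvone | [Li]OC1=C(C)[C@@H](C(C)=C)CC=C1C | intermediate
6 | 6-(1-hydroxyprop-2-en-1-yl)-6-methylcarvone; hydroxyallyl group trans and methyl cis to isopropenyl; carbinol epimers (left open) | O=C1C(C)=CC[C@H](C(C)=C)[C@@]1(C)C(O)C=C | intermediate
7 | 6-acryloyl-6-methylcarvone; acryloyl trans to isopropenyl (precursor of the key step) | O=C1C(C)=CC[C@H](C(C)=C)[C@@]1(C)C(=O)C=C | intermediate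
8 | trans-fused 4,4,8,10-tetramethyldecal-7-ene-1,9-dione; H-5 anti to the C10 methyl (product of the key step) | O=C1C(C)=CC[C@@H]2C(C)(C)CCC(=O)[C@@]12C | intermediate
9 | C1 lithium enolate of 8 (C1=C2) | O=C1C(C)=CC[C@@H]2C(C)(C)CC=C(O[Li])[C@@]12C | intermediate
10 | 2-(phenylselanyl)-4,4,8,10-tetramethyldecal-7-ene-1,9-dione; selenium anti to the C10 methyl | O=C1C(C)=CC[C@@H]2C(C)(C)C[C@@H]([Se]c3ccccc3)C(=O)[C@@]12C | intermediate
11 | 1-hydroxy-2-(phenylselanyl)-4,4,8,10-tetramethyldecal-7-en-9-one; C1 hydroxyl equatorial, syn to the C10 methyl | O=C1C(C)=CC[C@@H]2C(C)(C)C[C@@H]([Se]c3ccccc3)[C@H](O)[C@@]12C | intermediate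
12 | selenoxide of 11 | O=C1C(C)=CC[C@@H]2C(C)(C)C[C@@H]([Se](=O)c3ccccc3)[C@H](O)[C@@]12C | intermediate
13 | 1-hydroxy-4,4,8,10-tetramethyldecala-2,7-dien-9-one; C1 hydroxyl syn to the C10 methyl | O=C1C(C)=CC[C@@H]2C(C)(C)C=C[C@H](O)[C@@]12C | intermediate
14 | 1,2,3-trihydroxy-4,4,8,10-tetramethyldecal-7-en-9-one; C2 and C3 hydroxyls cis to each other and anti to the C10 methyl, C1 hydroxyl syn | O=C1C(C)=CC[C@@H]2C(C)(C)[C@@H](O)[C@@H](O)[C@H](O)[C@@]12C | intermediate
15 | 2,3-O-isopropylidene derivative of 14, C1 hydroxyl free | O=C1C(C)=CC[C@@H]2C(C)(C)[C@@H](OC3(C)C)[C@@H](O3)[C@H](O)[C@@]12C | intermediate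
16 | C1 O-phenyl thionocarbonate of 15 | O=C1C(C)=CC[C@@H]2C(C)(C)[C@@H](OC3(C)C)[C@@H](O3)[C@H](OC(=S)Oc4ccccc4)[C@@]12C | intermediate
17 | 2,3-O-isopropylidenedioxy-4,4,8,10-tetramethyldecal-7-en-9-one (C1 = CH2); acetonide anti to the C10 methyl | O=C1C(C)=CC[C@@H]2C(C)(C)[C@@H](OC3(C)C)[C@@H](O3)C[C@@]12C | intermediate
18 | (S)-(−)-citronellol | OCC[C@@H](C)CCC=C(C)C | starting material
19 | (S)-citronellol tert-butyldimethylsilyl ether | CC(C)(C)[Si](C)(C)OCC[C@@H](C)CCC=C(C)C | intermediate
20 | (S)-6-(tert-butyldimethylsilyloxy)-4-methylhexanoic acid | CC(C)(C)[Si](C)(C)OCC[C@@H](C)CCC(=O)O | intermediate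
21 | acyl hypoiodite of 20 | CC(C)(C)[Si](C)(C)OCC[C@@H](C)CCC(=O)OI | intermediate
22 | (R)-tert-butyl[(5-iodo-3-methylpentyl)oxy]dimethylsilane | CC(C)(C)[Si](C)(C)OCC[C@@H](C)CCI | intermediate
23 | 5-(tert-butyldimethylsilyloxy)-3-methylpentyllithium (configuration as in 22) | CC(C)(C)[Si](C)(C)OCC[C@@H](C)CC[Li] | intermediate
24 | 5-(tert-butyldimethylsilyloxy)-3-methylpentylcerium dichloride | CC(C)(C)[Si](C)(C)OCC[C@@H](C)CC[Ce](Cl)Cl | intermediate
25 | 9-hydroxy-labd-7-ene-2,3,15-triol 2,3-acetonide 15-TBS ether; side chain anti and C9 hydroxyl syn to the C10 methyl (expected) | CC(C)(C)[Si](C)(C)OCC[C@@H](C)CC[C@@]1(O)C(C)=CC[C@@H]2C(C)(C)[C@@H](OC3(C)C)[C@@H](O3)C[C@@]12C | intermediate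
26 | 7-oxo-labd-8-ene-2,3,15-triol 2,3-acetonide 15-TBS ether | CC(C)(C)[Si](C)(C)OCC[C@@H](C)CCC1=C(C)C(=O)C[C@@H]2C(C)(C)[C@@H](OC3(C)C)[C@@H](O3)C[C@@]12C | intermediate
27 | C7 lithium enolate (C7=C8) from 26; H-9 anti to the C10 methyl | CC(C)(C)[Si](C)(C)OCC[C@@H](C)CC[C@@H]1C(C)=C(O[Li])C[C@@H]2C(C)(C)[C@@H](OC3(C)C)[C@@H](O3)C[C@@]12C | intermediate
28 | labd-7-en-7-yl trifluoromethanesulfonate, 2,3-acetonide 15-TBS ether | CC(C)(C)[Si](C)(C)OCC[C@@H](C)CC[C@@H]1C(C)=C(OS(=O)(=O)C(F)(F)F)C[C@@H]2C(C)(C)[C@@H](OC3(C)C)[C@@H](O3)C[C@@]12C | intermediate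
29 | labd-7-ene-2,3,15-triol 2,3-acetonide 15-TBS ether | CC(C)(C)[Si](C)(C)OCC[C@@H](C)CC[C@@H]1C(C)=CC[C@@H]2C(C)(C)[C@@H](OC3(C)C)[C@@H](O3)C[C@@]12C | intermediate
30 | (2S,3R,5S,9R,10S,13S)-labd-7-ene-2,3,15-triol | OCC[C@@H](C)CC[C@@H]1C(C)=CC[C@@H]2C(C)(C)[C@@H](O)[C@@H](O)C[C@@]12C | intermediate
31 | CNP0144124.1: (2S,3R,5S,9R,10S,13S)-3-hydroxylabd-7-ene-2,15-diyl diacetate; 2-OAc equatorial and 3-OH axial, both anti to the C10 methyl; H-5 and H-9 anti to the C10 methyl | CC(=O)OCC[C@@H](C)CC[C@@H]1C(C)=CC[C@@H]2C(C)(C)[C@@H](O)[C@@H](OC(C)=O)C[C@@]12C | target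

**Step count**
Total: 20 steps. Longest linear sequence: 17 steps (steps 1–11 and 15–20, from (S)-carvone); steps 12–14 prepare the side-chain iodide from (S)-citronellol.

**Steps most likely to fail, with fallbacks**

Step 4. The iron hydride may transfer hydrogen to the vinyl ketone instead of the isopropenyl group, so that the acceptor is reduced or the radical adds intermolecularly and oligomerises. The fallback generates the same C4 radical without a metal hydride in the presence of the acceptor. It sets out from 6: Mukaiyama hydration of the isopropenyl group (Co(acac)2, PhSiH3, O2, i-PrOH) should give the tertiary alcohol, the hydroxyallyl diol F1. Dess–Martin oxidation of the secondary allylic alcohol then gives the hydroxy vinyl ketone F2, and oxalyl chloride followed by water gives the tert-alkyl hydrogen oxalate F3. Visible-light photoredox decarboxylation of F3 (Ir[dF(CF3)ppy]2(dtbbpy)PF6, K2HPO4, DME/DMF, blue light) releases the tertiary C4 radical, which closes ring A by the same 6-endo Giese addition. The sequence comes back to the route at 8.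

Step 15. The C9 carbonyl is flanked by the quaternary C10 and the methyl-bearing C8, so 1,2-addition may be too slow and γ-deprotonation or electron-transfer reduction may take over. The fallback makes the C9–C11 bond by cross-coupling and sets out from 17: γ-deprotonation at C6 with LiN(SiMe3)2 and O-triflation with PhNTf2 should give the dienyl triflate F4 (C9 triflate, C8=C9 and C6=C7). Alkyllithium 23 is trapped with 9-methoxy-9-borabicyclo[3.3.1]nonane as the lithium alkyl(methoxy)borate F5, which is coupled with F4 in a B-alkyl Suzuki–Miyaura reaction (PdCl2(dppf), AsPh3, Cs2CO3, DMF/H2O) to the 6,8-diene F6. 1,4-Reduction of this homoannular diene with Li/NH3 and t-BuOH, with protonation at C9 anti to the C10 methyl, returns to the route at 29 and bypasses 25–28.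

Step 2. Acrolein may react by conjugate addition or polymerise, and the hindered aldolate may revert on work-up. The fallback uses an aldehyde without a Michael pathway and sets out from 3: the lithium enolate 5 is added to propanal to give the hydroxypropyl adduct F7, and Dess–Martin oxidation gives the propanoyl diketone F8, whose only enolisable position is the propanoyl CH2. LiN(i-Pr)2/TMSCl gives the silyl enol ether F9, and Saegusa–Ito oxidation with Pd(OAc)2 in MeCN introduces the vinyl group. The sequence comes back to the route at 7.

**Further compounds**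
F1 | step 4 | 6-(1-hydroxyprop-2-en-1-yl)-5-(2-hydroxypropan-2-yl)-2,6-dimethylcyclohex-2-en-1-one (relative configuration as in 6) | O=C1C(C)=CC[C@H](C(C)(C)O)[C@@]1(C)C(O)C=C
F2 | step 4 | 6-acryloyl-5-(2-hydroxypropan-2-yl)-2,6-dimethylcyclohex-2-en-1-one | O=C1C(C)=CC[C@H](C(C)(C)O)[C@@]1(C)C(=O)C=C
F3 | step 4 | tert-alkyl hydrogen oxalate of F2 | O=C1C(C)=CC[C@H](C(C)(C)OC(=O)C(O)=O)[C@@]1(C)C(=O)C=C
F4 | step 15 | dienyl triflate from 17 (C9 triflate, C8=C9 and C6=C7) | FC(F)(F)S(=O)(=O)OC1=C(C)C=C[C@@H]2C(C)(C)[C@@H](OC3(C)C)[C@@H](O3)C[C@@]12C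
F5 | step 15 | lithium B-[5-(tert-butyldimethylsilyloxy)-3-methylpentyl]-B-methoxy-9-borabicyclo[3.3.1]nonane borate | [Li+].CO[B-]1(CC[C@H](C)CCO[Si](C)(C)C(C)(C)C)C2CCCC1CCC2
F6 | step 15 | labda-6,8-diene-2,3,15-triol 2,3-acetonide 15-TBS ether | CC(C)(C)[Si](C)(C)OCC[C@@H](C)CCC1=C(C)C=C[C@@H]2C(C)(C)[C@@H](OC3(C)C)[C@@H](O3)C[C@@]12C
F7 | step 2 | 6-(1-hydroxypropyl)-6-methylcarvone (hydroxypropyl trans to isopropenyl; carbinol epimers) | O=C1C(C)=CC[C@H](C(C)=C)[C@@]1(C)C(O)CC
F8 | step 2 | 6-propanoyl-6-methylcarvone | O=C1C(C)=CC[C@H](C(C)=C)[C@@]1(C)C(=O)CC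
F9 | step 2 | trimethylsilyl enol ether of F8 | O=C1C(C)=CC[C@H](C(C)=C)[C@@]1(C)C(O[Si](C)(C)C)=CC
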